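## Retrosynthetic overview

1. The last step makes the C7–C8 bond (germacrane numbering) by an umpolung allylation. The 2‑(methoxycarbonyl)allyl bromide is turned into an allylchromium reagent, so the enoate β‑carbon C7 attacks the aldehyde carbon C8; both carbons are normally electrophilic.
2. That one operation closes the ten‑membered carbocycle first and the γ‑lactone second (alkoxide onto the methyl ester), and sets C7 and C8 under a chiral chromium ligand.
3. The open‑chain precursor carries the C8 aldehyde as a lactol with the C14 hydroxyl, the chlorohydrin ester already on C15, and a bromomethyl enoate installed by cross‑metathesis.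
4. The C1=C10 olefin comes from an E‑selective Wittig reaction with a bifunctional ylide; DIBAL reduction then gives a five‑membered cyclic acetal that masks C14‑OH and the C8 aldehyde together.
5. The C4=C5 olefin comes from anti‑carbomagnesiation of propargyl alcohol with allyl trapping; the side‑chain acid comes from the commercial (R)‑bromohydrin acid.

Assumptions: the hemiacetal and acetal carbons of 7, 13, 14, 18, 20, 21 and 22 are epimer mixtures that are erased later and are left unspecified. L* is C2‑symmetric 1,8‑bis(4‑isopropyl‑4,5‑dihydro‑1,3‑oxazol‑2‑yl)‑3,6‑di‑tert‑butyl‑9H‑carbazole; the ligand enantiomer is chosen so that a model aldehyde shows Re‑face delivery.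

## Route

Step 1
Reactants: 1 prop‑2‑yn‑1‑ol; 2 2‑(2‑bromoethyl)‑1,3‑dioxolane; 3 allyl bromide
Product: 6 (2Z)‑2‑[2‑(1,3‑dioxolan‑2‑yl)ethyl]hexa‑2,5‑dien‑1‑ol, via Grignard reagent 4 (not isolated), via alkenylmagnesium chelate 5 (not isolated)
Conditions: Mg, THF, 20 °C (2 → 4, 3.0 equiv); 1, CuI (10 mol%), THF–Et2O, −10 °C → rt, 12 h; then 3 (2.5 equiv), 0 °C → rt; aq. NH4Cl
Reagents that add atoms: none
Why: Copper‑catalysed anti‑carbomagnesiation of propargyl alcohol (Duboudin–Jousseaume reaction) puts the alkyl group on the internal carbon and magnesium cis to CH2O in a five‑membered chelate, so copper‑mediated allylation fixes the C4=C5 olefin with CH2OH and allyl cis.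

Step 2
Reactants: 6
Product: 7 (5Z)‑5‑(but‑3‑en‑1‑ylidene)oxan‑2‑ol
Conditions: 1 M aq. HCl, THF, rt, 6 h
Reagents that add atoms: water, O
Why: Acid‑catalysed acetal hydrolysis frees the aldehyde, which closes on the δ‑hydroxyl as a six‑membered lactol; the skipped diene and allylic alcohol tolerate dilute acid at room temperature.

Step 3
Reactants: 8 methyl (triphenyl‑λ5‑phosphanylidene)acetate (2.0 equiv); 9 2‑bromo‑N‑methoxy‑N‑methylacetamide
Product: 11 methyl 4‑[methoxy(methyl)amino]‑4‑oxo‑2‑(triphenyl‑λ5‑phosphanylidene)butanoate, via phosphonium bromide 10 (not isolated)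
Conditions: EtOAc, rt → 50 °C, 16 h; filter off the precipitated phosphonium salt
Reagents that add atoms: none
Why: C‑alkylation of a stabilised ylide by an α‑bromo amide followed by transylidation, in which the second equivalent of 8 deprotonates the new phosphonium salt.

Step 4
Reactants: 7; 11
Product: 12 methyl (2E,6Z)‑6‑(hydroxymethyl)‑2‑{2‑[methoxy(methyl)amino]‑2‑oxoethyl}deca‑2,6,9‑trienoate
Conditions: toluene, 90 °C, 16 h
Reagents that add atoms: none
Why: Wittig olefination of the lactol through its open hydroxy aldehyde with an α‑substituted ester ylide is E‑selective, placing the chain trans to CO2Me (C14) and cis to the CH2C(O)N arm (C9) as the C1=C10 olefin requires.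

Step 5
Reactants: 12
Product: 14 (2Z)‑2‑{3‑[(3E)‑5‑methoxyoxolan‑3‑ylidene]propyl}hexa‑2,5‑dien‑1‑ol, via lactol 13 (not isolated)
Conditions: i‑Bu2AlH (4.5 equiv), CH2Cl2, −78 °C, 2 h; then MeOH, then 3 M HCl in MeOH to pH 1–2, −78 → 0 °C, 1 h; NaHCO3
Reagents that add atoms: methanol, CO
Why: i‑Bu2AlH reduces the conjugated ester to the allylic alcohol and stops at the chelated aluminium hemiaminal of the Weinreb amide (Weinreb amide reduction); acidic methanol releases the aldehyde, which the neighbouring C14 hydroxyl traps as a five‑membered methyl acetal (Fischer‑type acetalisation).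

Step 6
Reactants: 15 (2R)‑3‑bromo‑2‑hydroxy‑2‑methylpropanoic acid
Product: 17 (2R)‑3‑chloro‑2‑hydroxy‑2‑methylpropanoic acid, via sodium glycidate 16 (not isolated)
Conditions: NaOH (2.1 equiv), H2O, 0 °C → rt, 2 h; then conc. HCl (6 equiv), 0 °C → rt, 12 h
Reagents that add atoms: hydrogen chloride, Cl
Why: Intramolecular Williamson closure to the glycidate and SN2 opening by chloride at the unhindered CH2 both leave the quaternary stereocentre untouched, so the spatial arrangement of the (R)‑bromo acid is carried into the (R)‑chloro acid.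

Step 7
Reactants: 14; 17
Product: 18 (2Z)‑2‑{3‑[(3E)‑5‑methoxyoxolan‑3‑ylidene]propyl}hexa‑2,5‑dien‑1‑yl (2R)‑3‑chloro‑2‑hydroxy‑2‑methylpropanoate
Conditions: PPh3, DIAD, THF, 0 °C → rt
Reagents that add atoms: none
Why: Mitsunobu esterification activates only the single free primary allylic hydroxyl (C15), while the hindered tertiary hydroxyl of the acid stays inert and its stereocentre is not involved.

Step 8
Reactants: 18; 19 methyl 2‑(bromomethyl)prop‑2‑enoate
Product: 20 methyl (2Z,5Z)‑2‑(bromomethyl)‑6‑({[(2R)‑3‑chloro‑2‑hydroxy‑2‑methylpropanoyl]oxy}methyl)‑9‑[(3E)‑5‑methoxyoxolan‑3‑ylidene]nona‑2,5‑dienoate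
Conditions: second‑generation Hoveyda–Grubbs catalyst RuCl2(SIMes)(=CH‑C6H4‑2‑O‑i‑Pr) (5 mol%), 19 (4 equiv), CH2Cl2, 40 °C, 12 h
Reagents that add atoms: none
Why: Olefin cross‑metathesis joins the only monosubstituted olefin with the 1,1‑disubstituted acrylate; the trisubstituted olefins do not engage, and the enoate geometry is not critical because it is not transferred in step 10.

Step 9
Reactants: 20
Product: 21 methyl (2Z,5Z)‑2‑(bromomethyl)‑6‑({[(2R)‑3‑chloro‑2‑hydroxy‑2‑methylpropanoyl]oxy}methyl)‑9‑[(3E)‑5‑hydroxyoxolan‑3‑ylidene]nona‑2,5‑dienoate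
Conditions: AcOH–THF–H2O (3:1:1), rt, 4 h
Reagents that add atoms: water, O
Why: Mild acid hydrolysis of the furanoside‑type acetal gives the lactol, which holds the β,γ‑unsaturated C8 aldehyde in masked form and leaves the allylic bromide and both esters intact.

Step 10
Reactants: 21
Product: 24 [(3aR,5Z,9E,11aS)‑10‑(hydroxymethyl)‑3‑methylidene‑2‑oxo‑2,3,3a,4,7,8,11,11a‑octahydrocyclodeca[b]furan‑6‑yl]methyl (2R)‑3‑chloro‑2‑hydroxy‑2‑methylpropanoate, via allylchromium species 22 (not isolated), via hydroxy ester 23 (not isolated)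
Conditions: CrCl2 (4 equiv), L* (4.4 equiv, enantiomer giving the 8S alcohol), i‑Pr2NEt (4.4 equiv), THF, rt, 1 h; 21 added over 12 h (final 2 mM), rt; then 40 °C, 2 h; aq. citric acid
Reagents that add atoms: none
Why: Proposed new method: two CrCl2 reduce the allylic bromide to a σ‑allyl complex of trivalent chromium that equilibrates by 1,3‑metal shift, so the enoate β‑carbon C7 attacks the aldehyde carbon C8 of the ring‑opened lactol through a six‑membered chair with both tether arms (C6 and C9) pseudo‑equatorial, giving the anti adduct and hence the trans lactone when the chromium alkoxide acylates on the methyl ester, while the C2‑symmetric ligand directs Re‑face attack (8S, and with anti addition 7R); the closest known reactions are the chromium‑catalysed enantioselective 2‑(alkoxycarbonyl)allylation of aldehydes (Nozaki–Hiyama–Kishi type), Barbier macrocyclisations to ten‑membered germacranolide rings, and chromium‑mediated additions to lactols as latent hydroxy aldehydes.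

## Compound list

1 | prop‑2‑yn‑1‑ol | C#CCO | starting material
2 | 2‑(2‑bromoethyl)‑1,3‑dioxolane | BrCCC1OCCO1 | starting material
3 | allyl bromide | C=CCBr | starting material
4 | [2‑(1,3‑dioxolan‑2‑yl)ethyl]magnesium bromide | Br[Mg]CCC1OCCO1 | intermediate
5 | 4‑[2‑(1,3‑dioxolan‑2‑yl)ethyl]‑2,5‑dihydro‑1,2‑oxamagnesole (alkenylmagnesium chelate) | C1(CCC2OCCO2)=C[Mg]OC1 | intermediate
6 | (2Z)‑2‑[2‑(1,3‑dioxolan‑2‑yl)ethyl]hexa‑2,5‑dien‑1‑ol | C=CC/C=C(\CO)CCC1OCCO1 | intermediate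
7 | (5Z)‑5‑(but‑3‑en‑1‑ylidene)oxan‑2‑ol (lactol of (4Z)‑4‑(hydroxymethyl)octa‑4,7‑dienal) | OC1CC/C(CO1)=C/CC=C | intermediate
8 | methyl (triphenyl‑λ5‑phosphanylidene)acetate | COC(=O)C=P(c1ccccc1)(c1ccccc1)c1ccccc1 | starting material
9 | 2‑bromo‑N‑methoxy‑N‑methylacetamide | CON(C)C(=O)CBr | starting material
10 | {1‑methoxy‑4‑[methoxy(methyl)amino]‑1,4‑dioxobutan‑2‑yl}triphenylphosphonium bromide | COC(=O)C(CC(=O)N(C)OC)[P+](c1ccccc1)(c1ccccc1)c1ccccc1.[Br-] | intermediate
11 | methyl 4‑[methoxy(methyl)amino]‑4‑oxo‑2‑(triphenyl‑λ5‑phosphanylidene)butanoate | COC(=O)C(CC(=O)N(C)OC)=P(c1ccccc1)(c1ccccc1)c1ccccc1 | intermediate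
12 | methyl (2E,6Z)‑6‑(hydroxymethyl)‑2‑{2‑[methoxy(methyl)amino]‑2‑oxoethyl}deca‑2,6,9‑trienoate | COC(=O)/C(CC(=O)N(C)OC)=C/CC/C(CO)=C/CC=C | intermediate
13 | (2Z)‑2‑{3‑[(3E)‑5‑hydroxyoxolan‑3‑ylidene]propyl}hexa‑2,5‑dien‑1‑ol | OC1C/C(CO1)=C\CC/C(CO)=C/CC=C | intermediate
14 | (2Z)‑2‑{3‑[(3E)‑5‑methoxyoxolan‑3‑ylidene]propyl}hexa‑2,5‑dien‑1‑ol | COC1C/C(CO1)=C\CC/C(CO)=C/CC=C | intermediate
15 | (2R)‑3‑bromo‑2‑hydroxy‑2‑methylpropanoic acid | OC(=O)[C@@](C)(O)CBr | starting material
16 | sodium (2S)‑2‑methyloxirane‑2‑carboxylate | [Na+].[O-]C(=O)[C@@]1(C)OC1 | intermediate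
17 | (2R)‑3‑chloro‑2‑hydroxy‑2‑methylpropanoic acid | OC(=O)[C@@](C)(O)CCl | intermediate
18 | (2Z)‑2‑{3‑[(3E)‑5‑methoxyoxolan‑3‑ylidene]propyl}hexa‑2,5‑dien‑1‑yl (2R)‑3‑chloro‑2‑hydroxy‑2‑methylpropanoate | COC1C/C(CO1)=C\CC/C(COC(=O)[C@@](C)(O)CCl)=C/CC=C | intermediate
19 | methyl 2‑(bromomethyl)prop‑2‑enoate | COC(=O)C(=C)CBr | starting material
20 | methyl (2Z,5Z)‑2‑(bromomethyl)‑6‑({[(2R)‑3‑chloro‑2‑hydroxy‑2‑methylpropanoyl]oxy}methyl)‑9‑[(3E)‑5‑methoxyoxolan‑3‑ylidene]nona‑2,5‑dienoate | COC1C/C(CO1)=C\CC/C(COC(=O)[C@@](C)(O)CCl)=C/C/C=C(\CBr)C(=O)OC | intermediate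
21 | methyl (2Z,5Z)‑2‑(bromomethyl)‑6‑({[(2R)‑3‑chloro‑2‑hydroxy‑2‑methylpropanoyl]oxy}methyl)‑9‑[(3E)‑5‑hydroxyoxolan‑3‑ylidene]nona‑2,5‑dienoate | OC1C/C(CO1)=C\CC/C(COC(=O)[C@@](C)(O)CCl)=C/C/C=C(\CBr)C(=O)OC | intermediate
22 | allylchromium dichloride derived from 21 (trivalent chromium; chiral ligand not drawn) | OC1C/C(CO1)=C\CC/C(COC(=O)[C@@](C)(O)CCl)=C/C/C=C(\C[Cr](Cl)Cl)C(=O)OC | intermediate
23 | methyl 2‑[(1R,2S,4E,8Z)‑8‑({[(2R)‑3‑chloro‑2‑hydroxy‑2‑methylpropanoyl]oxy}methyl)‑2‑hydroxy‑4‑(hydroxymethyl)cyclodeca‑4,8‑dien‑1‑yl]prop‑2‑enoate | O[C@H]1C/C(CO)=C\CC/C(COC(=O)[C@@](C)(O)CCl)=C/C[C@@H]1C(=C)C(=O)OC | intermediate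
24 | [(3aR,5Z,9E,11aS)‑10‑(hydroxymethyl)‑3‑methylidene‑2‑oxo‑2,3,3a,4,7,8,11,11a‑octahydrocyclodeca[b]furan‑6‑yl]methyl (2R)‑3‑chloro‑2‑hydroxy‑2‑methylpropanoate | C=C1C(=O)O[C@H]2C/C(CO)=C\CC/C(COC(=O)[C@@](C)(O)CCl)=C/C[C@H]12 | target

## Step count and risks

Total steps: 10. Longest linear sequence: 8 (steps 1, 2, 4, 5, 7, 8, 9, 10).

**Step 10 (ring closure).** Three things can go wrong: the lactol may open too slowly, so the allylchromium is protonated; the syn adduct (cis lactone) may form instead of the anti adduct; and the enantioselectivity may be low.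

**Step 5 (reduction and acetal formation).** Over‑reduction, migration of the β,γ‑double bond into conjugation, or loss of methanol to a 3‑alkylfuran in acidic methanol could erode the yield. The fallback sets out from 7 and comes back at 14, and never passes through the free aldehyde. Horner–Wadsworth–Emmons reaction of 7 with methyl 2‑(dimethoxyphosphoryl)‑4,4‑dimethoxybutanoate F1 (from trimethyl phosphonoacetate and bromoacetaldehyde dimethyl acetal, NaH, DMF, 90 °C; then NaH, THF with 7) gives methyl (2E,6Z)‑2‑(2,2‑dimethoxyethyl)‑6‑(hydroxymethyl)deca‑2,6,9‑trienoate F2, separated from its Z isomer. i‑Bu2AlH (CH2Cl2, −78 °C) reduces only the ester to (2E,6Z)‑2‑(2,2‑dimethoxyethyl)‑6‑(hydroxymethyl)deca‑2,6,9‑trien‑1‑ol F3. PPTS in CH2Cl2 then closes the C14 hydroxyl onto the dimethyl acetal to give 14.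

**Step 1 (three‑component coupling).** The acetal Grignard reagent is thermally fragile, and the direct allylation of the chelated alkenylmagnesium is the least secure part. The fallback sets out from 5 and comes back at 6. Iodine (THF, −20 °C) converts 5 into (2Z)‑2‑[2‑(1,3‑dioxolan‑2‑yl)ethyl]‑3‑iodoprop‑2‑en‑1‑ol F4, which is isolated. A Stille coupling with Bu3SnCH2CH=CH2 (Pd(PPh3)4, CuI, DMF, 50 °C) then forms the C5–C6 bond with retention of geometry and gives 6.

## Further compounds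

F1 | step 5 | methyl 2‑(dimethoxyphosphoryl)‑4,4‑dimethoxybutanoate | COC(=O)C(CC(OC)OC)P(=O)(OC)OC
F2 | step 5 | methyl (2E,6Z)‑2‑(2,2‑dimethoxyethyl)‑6‑(hydroxymethyl)deca‑2,6,9‑trienoate | COC(=O)/C(CC(OC)OC)=C/CC/C(CO)=C/CC=C
F3 | step 5 | (2E,6Z)‑2‑(2,2‑dimethoxyethyl)‑6‑(hydroxymethyl)deca‑2,6,9‑trien‑1‑ol | OC/C(CC(OC)OC)=C/CC/C(CO)=C/CC=C
F4 | step 1 | (2Z)‑2‑[2‑(1,3‑dioxolan‑2‑yl)ethyl]‑3‑iodoprop‑2‑en‑1‑ol | OC/C(CCC1OCCO1)=C\I
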